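## Retrosynthetic overview

1. The target comes from its tert-butyl ester. The (1E)-trisubstituted side-chain alkene is made by methyl cross-coupling on a (1Z)-dienyl triflate derived from a styryl ketone.
2. The C5 quaternary centre (next to the C4 quaternary centre) and the C6=C7 alkene come from a suprafacial [3,3] Claisen shift of a C7 tertiary allylic alcohol with a benzalacetone-derived enol ether.
3. The five-membered ring is formed second, by ring-closing metathesis of two alkenyl arms placed trans on a cyclohexenone by conjugate addition and iridium-catalysed allylation.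
4. Absolute configuration comes from a copper-catalysed ethyl addition that differentiates the two enantiotopic enone arms of a prochiral 4-methyl-4-carboxylate cyclohexadienone, followed by re-oxidation to the enone.
5. The six-membered ring is the benzene ring of tert-butyl benzoate, dearomatised by Birch reductive methylation and oxidised to the dienone.

Assumption: the ligand enantiomers named in steps 3 and 5 are those that give the drawn configurations (otherwise the mirror-image ligand is used), and tert-butyl benzoate, benzalacetone, 2-bromobut-1-ene and (E)-crotyl methyl carbonate are purchased.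

## Route

Step 1
Reactants: 1 tert-butyl benzoate
Product: 3 tert-butyl 1-methylcyclohexa-2,5-diene-1-carboxylate, via lithium ester dienolate 2 (not isolated)
Conditions: Li (2.2 equiv), NH3(l)/THF, t-BuOH (1 equiv), −78 °C; MeI; NH4Cl (aq)
Reagents that add atoms: iodomethane (CI)
Why: Birch reductive alkylation: the benzoate takes up two electrons, t-BuOH protonates the para carbon and dienolate 2 is C-methylated at the ipso carbon, which breaks the aromaticity and builds the methyl/carboxylate quaternary carbon (product still achiral).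

Step 2
Reactants: 3 tert-butyl 1-methylcyclohexa-2,5-diene-1-carboxylate
Product: 4 tert-butyl 1-methyl-4-oxocyclohexa-2,5-diene-1-carboxylate
Conditions: Rh2(C6H10NO)4 (dirhodium tetracaprolactamate, 1 mol%), t-BuOOH (5 equiv), K2CO3 (0.5 equiv), CH2Cl2, 25 °C
Reagents that add atoms: tert-butyl hydroperoxide (CC(C)(C)OO)
Why: Allylic C–H oxidation of the only doubly allylic CH2 gives the cross-conjugated dienone, which is still mirror-symmetric (prochiral at C1).

Step 3 (key step)
Reactants: 4 tert-butyl 1-methyl-4-oxocyclohexa-2,5-diene-1-carboxylate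
Product: 6 tert-butyl (1R)-2-ethyl-1-methyl-4-oxocyclohexa-2,5-diene-1-carboxylate, via ethylzinc dienolate 5 (not isolated)
Conditions: Cu(OTf)2 (2 mol%), ligand A [(S)-1,1'-binaphthyl-2,2'-diyl N,N-bis((R)-1-phenylethyl)phosphoramidite, 4 mol%], Et2Zn (1.1 equiv), toluene, −30 °C; then [Pd(C3H5)Cl]2 (2.5 mol%), diethyl allyl phosphate (1.2 equiv), 60 °C; NH4Cl (aq)
Reagents that add atoms: diethylzinc (CC[Zn]CC)
Why: Copper/phosphoramidite-catalysed asymmetric conjugate addition selects one of the two enantiotopic enone arms (ethyl enters anti to the pseudo-axial ester), and Saegusa–Ito-type allyl-palladium dehydrogenation of zinc enolate 5 flattens the new CH centre again, so the symmetry breaking is kept only as the (R) quaternary carbon.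

Step 4
Reactants: 6 tert-butyl (1R)-2-ethyl-1-methyl-4-oxocyclohexa-2,5-diene-1-carboxylate
Product: 7 tert-butyl (1R,6R)-6-(but-1-en-2-yl)-2-ethyl-1-methyl-4-[(trimethylsilyl)oxy]cyclohexa-2,4-diene-1-carboxylate
Conditions: but-1-en-2-ylMgBr (from 2-bromobut-1-ene and Mg, 1.3 equiv), CuBr·SMe2 (10 mol%), Me3SiCl (2 equiv), THF, −78 °C; Et3N, pentane, filter
Reagents that add atoms: but-1-en-2-ylmagnesium bromide, made in the flask from 2-bromobut-1-ene (C=C(CC)[Mg]Br); chlorotrimethylsilane (C[Si](C)(C)Cl)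
Why: Me3SiCl-accelerated copper-catalysed 1,4-addition goes to the unsubstituted enone arm (the β-ethyl arm is much slower) on the face opposite the tert-butoxycarbonyl group, which sets C6 cis to the 1-methyl, and the enolate is captured regiospecifically as the silyl dienol ether.

Step 5
Reactants: 7 tert-butyl (1R,6R)-6-(but-1-en-2-yl)-2-ethyl-1-methyl-4-[(trimethylsilyl)oxy]cyclohexa-2,4-diene-1-carboxylate
Product: 8 tert-butyl (1R,5S,6R)-5-[(2R)-but-3-en-2-yl]-6-(but-1-en-2-yl)-2-ethyl-1-methyl-4-oxocyclohex-2-ene-1-carboxylate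
Conditions: [Ir(C8H12)Cl]2 (2 mol%), ligand B [(S)-1,1'-binaphthyl-2,2'-diyl N,N-bis((S)-1-phenylethyl)phosphoramidite, 4 mol%], (E)-crotyl methyl carbonate (1.2 equiv), CsF (20 mol%), ZnF2 (50 mol%), DME, 50 °C
Reagents that add atoms: (E)-but-2-en-1-yl methyl carbonate (C/C=C/COC(=O)OC)
Why: Iridium-catalysed branched-selective allylic substitution of the silyl enol ether fixes the allylic methine as (R) under ligand control, while C5 ends trans to the neighbouring butenyl group both kinetically and, being epimerisable, thermodynamically.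

Step 6
Reactants: 8 tert-butyl (1R,5S,6R)-5-[(2R)-but-3-en-2-yl]-6-(but-1-en-2-yl)-2-ethyl-1-methyl-4-oxocyclohex-2-ene-1-carboxylate
Product: 9 tert-butyl (1R,4S,5S,6R)-5-[(2R)-but-3-en-2-yl]-6-(but-1-en-2-yl)-2-ethyl-4-hydroxy-1,4-dimethylcyclohex-2-ene-1-carboxylate
Conditions: MeMgBr (1.5 equiv), LaCl3·2LiCl (30 mol%), THF, −20 °C; NH4Cl (aq)
Reagents that add atoms: methylmagnesium bromide (C[Mg]Br)
Why: Lanthanum-promoted 1,2-Grignard addition to the enone, with methyl entering equatorially and anti to the adjacent branched substituent, gives the pseudo-axial tertiary allylic alcohol cis to the ester and removes the epimerisable α-position.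

Step 7
Reactants: 9 tert-butyl (1R,4S,5S,6R)-5-[(2R)-but-3-en-2-yl]-6-(but-1-en-2-yl)-2-ethyl-4-hydroxy-1,4-dimethylcyclohex-2-ene-1-carboxylate
Product: 10 tert-butyl (1R,3aR,4R,7S,7aS)-3,5-diethyl-7-hydroxy-1,4,7-trimethyl-3a,4,7,7a-tetrahydro-1H-indene-4-carboxylate
Conditions: second-generation Grubbs catalyst RuCl2(=CHPh)(PCy3)(C21H26N2) (5 mol%), CH2Cl2, 40 °C
Reagents that add atoms: none
Why: Ring-closing metathesis of the 1,1-disubstituted and the monosubstituted alkene, held trans-diequatorial, closes the trans-fused cyclopentene with its trisubstituted alkene and touches no stereocentre.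

Step 8
Reactants: 11 (E)-4-phenylbut-3-en-2-one (benzalacetone)
Product: 13 (E)-(3-methoxybuta-1,3-dien-1-yl)benzene, via benzalacetone dimethyl ketal 12 (not isolated)
Conditions: HC(OMe)3 (1.5 equiv), TsOH (1 mol%), 20 °C; then KHSO4 (cat.), 140 °C, distil off MeOH
Reagents that add atoms: trimethyl orthoformate (COC(OC)OC)
Why: Orthoformate ketalisation followed by acid-catalysed loss of methanol is the standard enol ether synthesis and leaves the styryl (E)-alkene untouched.

Step 9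
Reactants: 10 tert-butyl (1R,3aR,4R,7S,7aS)-3,5-diethyl-7-hydroxy-1,4,7-trimethyl-3a,4,7,7a-tetrahydro-1H-indene-4-carboxylate; 13 (E)-(3-methoxybuta-1,3-dien-1-yl)benzene
Product: 16 tert-butyl (1R,3aR,4R,5S,7aS)-3,5-diethyl-1,4,7-trimethyl-5-[(3E)-2-oxo-4-phenylbut-3-en-1-yl]-3a,4,5,7a-tetrahydro-1H-indene-4-carboxylate, via mixed methyl ketal 14 (not isolated), via allyl dienyl ether 15 (not isolated)
Conditions: 13 (4 equiv), propionic acid (5 mol%), toluene, 110 °C, sealed tube
Reagents that add atoms: none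
Why: Saucy–Marbet-type ketal Claisen rearrangement: the alcohol adds to the enol ether, methanol is lost, and the suprafacial [3,3] shift through the pseudo-axial C–O bond delivers the CH2 to C5 on the ester face, creating the second quaternary centre (S) and moving the ring alkene to C6=C7.

Step 10
Reactants: 16 tert-butyl (1R,3aR,4R,5S,7aS)-3,5-diethyl-1,4,7-trimethyl-5-[(3E)-2-oxo-4-phenylbut-3-en-1-yl]-3a,4,5,7a-tetrahydro-1H-indene-4-carboxylate
Product: 18 tert-butyl (1R,3aR,4R,5R,7aS)-3,5-diethyl-1,4,7-trimethyl-5-[(1Z,3E)-4-phenyl-2-{[(trifluoromethyl)sulfonyl]oxy}buta-1,3-dien-1-yl]-3a,4,5,7a-tetrahydro-1H-indene-4-carboxylate, via potassium (Z)-dienolate 17 (not isolated)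
Conditions: KN(SiMe3)2 (1.1 equiv), THF, −78 °C; PhNTf2 (1.2 equiv), −78 to 0 °C; NH4Cl (aq)
Reagents that add atoms: N-phenylbis(trifluoromethanesulfonimide) (O=S(=O)(N(c1ccccc1)S(=O)(=O)C(F)(F)F)C(F)(F)F)
Why: Enol triflate formation: the only enolisable position is the neopentyl CH2, and the bulky quaternary carbon sits cis to oxygen and away from the styryl group, so the (1Z,3E)-dienyl triflate results (the C5 descriptor changes to R only through CIP priorities).

Step 11
Reactants: 18 tert-butyl (1R,3aR,4R,5R,7aS)-3,5-diethyl-1,4,7-trimethyl-5-[(1Z,3E)-4-phenyl-2-{[(trifluoromethyl)sulfonyl]oxy}buta-1,3-dien-1-yl]-3a,4,5,7a-tetrahydro-1H-indene-4-carboxylate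
Product: 19 tert-butyl (1R,3aR,4R,5S,7aS)-3,5-diethyl-1,4,7-trimethyl-5-[(1E,3E)-2-methyl-4-phenylbuta-1,3-dien-1-yl]-3a,4,5,7a-tetrahydro-1H-indene-4-carboxylate
Conditions: MeZnCl (2 equiv), Pd(PPh3)4 (5 mol%), THF, 50 °C
Reagents that add atoms: methylzinc chloride (C[Zn]Cl)
Why: Negishi coupling replaces OTf by methyl with retention at the sp2 carbon, so the (1Z)-triflate gives the (1E,3E)-diene.

Step 12
Reactants: 19 tert-butyl (1R,3aR,4R,5S,7aS)-3,5-diethyl-1,4,7-trimethyl-5-[(1E,3E)-2-methyl-4-phenylbuta-1,3-dien-1-yl]-3a,4,5,7a-tetrahydro-1H-indene-4-carboxylate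
Product: 21 (1R,3aR,4R,5S,7aS)-3,5-diethyl-1,4,7-trimethyl-5-[(1E,3E)-2-methyl-4-phenylbuta-1,3-dien-1-yl]-3a,4,5,7a-tetrahydro-1H-indene-4-carboxylic acid (CNP0226943.1), via trimethylsilyl ester 20 (not isolated)
Conditions: Me3SiOTf (2 equiv), 2,6-lutidine (3 equiv), CH2Cl2, 0 °C; NaHCO3 (aq), then pH 5 buffer
Reagents that add atoms: none
Why: Silyl triflate-mediated tert-butyl ester cleavage (loss of isobutene to silyl ester 20, hydrolysed on work-up) frees the hindered acid without strong protic acid, which could lactonise this γ,δ-unsaturated acid; no stereocentre is affected.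

## Compound list

1 | tert-butyl benzoate | CC(C)(C)OC(=O)c1ccccc1 | starting material
2 | lithium dienolate of tert-butyl cyclohexa-2,5-diene-1-carboxylate | CC(C)(C)OC(O[Li])=C1C=CCC=C1 | intermediate (not isolated)
3 | tert-butyl 1-methylcyclohexa-2,5-diene-1-carboxylate | CC(C)(C)OC(=O)C1(C)C=CCC=C1 | intermediate
4 | tert-butyl 1-methyl-4-oxocyclohexa-2,5-diene-1-carboxylate | CC(C)(C)OC(=O)C1(C)C=CC(=O)C=C1 | intermediate
5 | tert-butyl (1R,6R)-6-ethyl-4-[(ethylzincio)oxy]-1-methylcyclohexa-2,4-diene-1-carboxylate | CC(C)(C)OC(=O)[C@]1(C)C=CC(O[Zn]CC)=C[C@H]1CC | intermediate (not isolated)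
6 | tert-butyl (1R)-2-ethyl-1-methyl-4-oxocyclohexa-2,5-diene-1-carboxylate | CC(C)(C)OC(=O)[C@]1(C)C=CC(=O)C=C1CC | intermediate
7 | tert-butyl (1R,6R)-6-(but-1-en-2-yl)-2-ethyl-1-methyl-4-[(trimethylsilyl)oxy]cyclohexa-2,4-diene-1-carboxylate | CC(C)(C)OC(=O)[C@]1(C)[C@@H](C(=C)CC)C=C(O[Si](C)(C)C)C=C1CC | intermediate
8 | tert-butyl (1R,5S,6R)-5-[(2R)-but-3-en-2-yl]-6-(but-1-en-2-yl)-2-ethyl-1-methyl-4-oxocyclohex-2-ene-1-carboxylate | CC(C)(C)OC(=O)[C@]1(C)[C@@H](C(=C)CC)[C@H]([C@H](C)C=C)C(=O)C=C1CC | intermediate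
9 | tert-butyl (1R,4S,5S,6R)-5-[(2R)-but-3-en-2-yl]-6-(but-1-en-2-yl)-2-ethyl-4-hydroxy-1,4-dimethylcyclohex-2-ene-1-carboxylate | CC(C)(C)OC(=O)[C@]1(C)[C@@H](C(=C)CC)[C@H]([C@H](C)C=C)[C@](C)(O)C=C1CC | intermediate
10 | tert-butyl (1R,3aR,4R,7S,7aS)-3,5-diethyl-7-hydroxy-1,4,7-trimethyl-3a,4,7,7a-tetrahydro-1H-indene-4-carboxylate | CCC1=C[C@@H](C)[C@@H]2[C@](C)(O)C=C(CC)[C@](C)(C(=O)OC(C)(C)C)[C@@H]12 | intermediate
11 | (E)-4-phenylbut-3-en-2-one (benzalacetone) | CC(=O)/C=C/c1ccccc1 | starting material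
12 | (E)-(3,3-dimethoxybut-1-en-1-yl)benzene | COC(C)(OC)/C=C/c1ccccc1 | intermediate (not isolated)
13 | (E)-(3-methoxybuta-1,3-dien-1-yl)benzene | COC(=C)/C=C/c1ccccc1 | intermediate
14 | tert-butyl (1R,3aR,4R,7S,7aS)-3,5-diethyl-7-{[(3E)-2-methoxy-4-phenylbut-3-en-2-yl]oxy}-1,4,7-trimethyl-3a,4,7,7a-tetrahydro-1H-indene-4-carboxylate (both ketal epimers) | CCC1=C[C@@H](C)[C@@H]2[C@](C)(OC(C)(OC)/C=C/c3ccccc3)C=C(CC)[C@](C)(C(=O)OC(C)(C)C)[C@@H]12 | intermediate (not isolated)
15 | tert-butyl (1R,3aR,4R,7S,7aS)-3,5-diethyl-1,4,7-trimethyl-7-{[(3E)-4-phenylbuta-1,3-dien-2-yl]oxy}-3a,4,7,7a-tetrahydro-1H-indene-4-carboxylate | CCC1=C[C@@H](C)[C@@H]2[C@](C)(OC(=C)/C=C/c3ccccc3)C=C(CC)[C@](C)(C(=O)OC(C)(C)C)[C@@H]12 | intermediate (not isolated)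
16 | tert-butyl (1R,3aR,4R,5S,7aS)-3,5-diethyl-1,4,7-trimethyl-5-[(3E)-2-oxo-4-phenylbut-3-en-1-yl]-3a,4,5,7a-tetrahydro-1H-indene-4-carboxylate | CCC1=C[C@@H](C)[C@@H]2C(C)=C[C@@](CC(=O)/C=C/c3ccccc3)(CC)[C@](C)(C(=O)OC(C)(C)C)[C@@H]12 | intermediate
17 | potassium (1Z,3E)-dienolate of 16 | CCC1=C[C@@H](C)[C@@H]2C(C)=C[C@@](/C=C(O[K])/C=C/c3ccccc3)(CC)[C@](C)(C(=O)OC(C)(C)C)[C@@H]12 | intermediate (not isolated)
18 | tert-butyl (1R,3aR,4R,5R,7aS)-3,5-diethyl-1,4,7-trimethyl-5-[(1Z,3E)-4-phenyl-2-{[(trifluoromethyl)sulfonyl]oxy}buta-1,3-dien-1-yl]-3a,4,5,7a-tetrahydro-1H-indene-4-carboxylate | CCC1=C[C@@H](C)[C@@H]2C(C)=C[C@@](/C=C(OS(=O)(=O)C(F)(F)F)/C=C/c3ccccc3)(CC)[C@](C)(C(=O)OC(C)(C)C)[C@@H]12 | intermediate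
19 | tert-butyl (1R,3aR,4R,5S,7aS)-3,5-diethyl-1,4,7-trimethyl-5-[(1E,3E)-2-methyl-4-phenylbuta-1,3-dien-1-yl]-3a,4,5,7a-tetrahydro-1H-indene-4-carboxylate | CCC1=C[C@@H](C)[C@@H]2C(C)=C[C@@](/C=C(C)/C=C/c3ccccc3)(CC)[C@](C)(C(=O)OC(C)(C)C)[C@@H]12 | intermediate
20 | trimethylsilyl (1R,3aR,4R,5S,7aS)-3,5-diethyl-1,4,7-trimethyl-5-[(1E,3E)-2-methyl-4-phenylbuta-1,3-dien-1-yl]-3a,4,5,7a-tetrahydro-1H-indene-4-carboxylate | CCC1=C[C@@H](C)[C@@H]2C(C)=C[C@@](/C=C(C)/C=C/c3ccccc3)(CC)[C@](C)(C(=O)O[Si](C)(C)C)[C@@H]12 | intermediate (not isolated)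
21 | (1R,3aR,4R,5S,7aS)-3,5-diethyl-1,4,7-trimethyl-5-[(1E,3E)-2-methyl-4-phenylbuta-1,3-dien-1-yl]-3a,4,5,7a-tetrahydro-1H-indene-4-carboxylic acid | CCC1=C[C@@H](C)[C@@H]2C(C)=C[C@@](/C=C(C)/C=C/c3ccccc3)(CC)[C@](C)(C(=O)O)[C@@H]12 | target

## Step count and risks

Total step count: 12 (steps 1–12). Longest linear sequence: 11 (steps 1–7 and 9–12, from tert-butyl benzoate); step 8 is a one-step side branch.

The three steps most likely to fail:

**Step 3.** The arm selection needs both high catalyst enantioselectivity and high anti-to-ester diastereoselectivity, because after dehydrogenation the wrong-face adduct of the other arm becomes the enantiomer of 6. The residual ethyl–zinc bond may also add to the new dienone.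

**Step 5.** The nucleophilic carbon is flanked by a branched centre and must attack the substituted terminus of the iridium allyl, so low conversion or linear product is possible. The fallback sets out from 7 and returns at 8, and makes the same bond by conjugate addition instead. TiCl4-mediated Mukaiyama aldol of 7 with acetaldehyde at −78 °C gives tert-butyl (1R,5R,6R)-6-(but-1-en-2-yl)-2-ethyl-5-(1-hydroxyethyl)-1-methyl-4-oxocyclohex-2-ene-1-carboxylate F1 (carbinol epimers). MsCl/Et3N then DBU gives tert-butyl (1R,5E,6S)-6-(but-1-en-2-yl)-2-ethyl-5-ethylidene-1-methyl-4-oxocyclohex-2-ene-1-carboxylate F2. 1,4-Addition of a vinyl cuprate (vinylMgBr, CuBr·SMe2, Me3SiCl) to the exocyclic enone, anti to the butenyl group, and equilibrating protonation give 8 together with its epimer at the new methine, separated by chromatography.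

**Step 9.** The tertiary allylic alcohol can ionise or dehydrate under acid and heat, and the shift must build a quaternary centre next to another one. The correct C5 configuration also depends on the step 6 alcohol being the epimer cis to the ester. The fallback sets out from 10 and returns at 16, and uses a base-mediated rearrangement and assembles the styryl ketone in two C–C bond formations. Diketene/DMAP acetoacetylation of 10 gives tert-butyl (1R,3aR,4R,7S,7aS)-3,5-diethyl-1,4,7-trimethyl-7-[(3-oxobutanoyl)oxy]-3a,4,7,7a-tetrahydro-1H-indene-4-carboxylate F3. Dianion Carroll rearrangement (LiN(iPr)2, 2.2 equiv, THF, −78 to 65 °C) and decarboxylation in warm toluene give tert-butyl (1R,3aR,4R,5S,7aS)-3,5-diethyl-1,4,7-trimethyl-5-(2-oxopropyl)-3a,4,5,7a-tetrahydro-1H-indene-4-carboxylate F4. Claisen–Schmidt condensation at the methyl group with benzaldehyde (LiN(SiMe3)2, PhCHO; then MsCl, Et3N) gives 16.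

## Further compounds

F1 | step 5 | tert-butyl (1R,5R,6R)-6-(but-1-en-2-yl)-2-ethyl-5-(1-hydroxyethyl)-1-methyl-4-oxocyclohex-2-ene-1-carboxylate (carbinol epimers) | CC(C)(C)OC(=O)[C@]1(C)[C@@H](C(=C)CC)[C@H](C(C)O)C(=O)C=C1CC
F2 | step 5 | tert-butyl (1R,5E,6S)-6-(but-1-en-2-yl)-2-ethyl-5-ethylidene-1-methyl-4-oxocyclohex-2-ene-1-carboxylate | CC(C)(C)OC(=O)[C@]1(C)[C@@H](C(=C)CC)/C(=C\C)C(=O)C=C1CC
F3 | step 9 | tert-butyl (1R,3aR,4R,7S,7aS)-3,5-diethyl-1,4,7-trimethyl-7-[(3-oxobutanoyl)oxy]-3a,4,7,7a-tetrahydro-1H-indene-4-carboxylate | CCC1=C[C@@H](C)[C@@H]2[C@](C)(OC(=O)CC(C)=O)C=C(CC)[C@](C)(C(=O)OC(C)(C)C)[C@@H]12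
F4 | step 9 | tert-butyl (1R,3aR,4R,5S,7aS)-3,5-diethyl-1,4,7-trimethyl-5-(2-oxopropyl)-3a,4,5,7a-tetrahydro-1H-indene-4-carboxylate | CCC1=C[C@@H](C)[C@@H]2C(C)=C[C@@](CC(C)=O)(CC)[C@](C)(C(=O)OC(C)(C)C)[C@@H]12
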